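**Retrosynthetic overview**

1. Target 14 ← fluoride desilylation of tetrasilyl ether 13 ← Sandmeyer exchange of NH2 for Br at C2 (from 11) ← amine-directed bromination at C3 (from 10) ← reduction of dinitro compound 9.
2. Key disconnection, in both rings at once: C1–C2 and C2–C3. In each benzene ring (C1 bears the CH2O arm C7, C2 and C3 bear Br, C4 and C5 bear OH, C6 bears H) the array C7–C1–C6(H)–C5(O)–C4(O)–C3 is the carbon–oxygen array of kojic acid (CH2OH carbon, pyranone C2, C3–H, C4=O, C5–OH, C6–H). Only C2 is missing; one molecule of nitromethane per ring supplies it in place of the ring oxygen.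
3. The key-step precursor 5, a bis(kojyl) ether, comes from Ag2O coupling of alcohol 3 with bromide 4, both made from kojic acid 1 through bis(silyl) ether 2.
4. Ring order: the two pyranone rings are bought with kojic acid, the two benzene rings are formed together in step 5, and no ring is formed afterwards.

Key step: step 5

Remark: the target has no stereocenter. Nitronate attack is assumed at the unsubstituted alpha carbon of each pyrylium ring (pyranone C6); attack at the other alpha carbon would give the same arene. The 2-nitrobenzyl ethers (9 and the related fallback compounds) are light-sensitive and are handled in the dark.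

**Route**

Step 1
Reactants: 1 kojic acid
Product: 2 5-(tert-butyldimethylsilyloxy)-2-[(tert-butyldimethylsilyloxy)methyl]-4H-pyran-4-one
Conditions: TBSCl (2.4 equiv), imidazole (5 equiv), DMF, rt
Reagents that add atoms: tert-butyldimethylsilyl chloride, CC(C)(C)[Si](C)(C)Cl
Why: Standard silyl protection with TBSCl and imidazole should silylate both the enolic 5-OH and the primary alcohol and leave the pyranone untouched.

Step 2
Reactants: 2 5-(tert-butyldimethylsilyloxy)-2-[(tert-butyldimethylsilyloxy)methyl]-4H-pyran-4-one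
Product: 3 5-(tert-butyldimethylsilyloxy)-2-(hydroxymethyl)-4H-pyran-4-one
Conditions: AcOH/THF/H2O (3:1:1), rt
Reagents that add atoms: none
Why: Selective acid-catalysed desilylation should work because a primary alkyl silyl ether hydrolyses much faster than the silyl ether on the weakly basic, electron-poor pyranone oxygen, which behaves like an aryl silyl ether.

Step 3
Reactants: 3 5-(tert-butyldimethylsilyloxy)-2-(hydroxymethyl)-4H-pyran-4-one (half of the material)
Product: 4 2-(bromomethyl)-5-(tert-butyldimethylsilyloxy)-4H-pyran-4-one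
Conditions: CBr4, PPh3, CH2Cl2, 0 °C
Reagents that add atoms: carbon tetrabromide, BrC(Br)(Br)Br
Why: The Appel reaction should convert the primary alcohol into the bromide under neutral conditions that spare the silyl ether and the vinylogous ester carbonyl.

Step 4
Reactants: 3 5-(tert-butyldimethylsilyloxy)-2-(hydroxymethyl)-4H-pyran-4-one; 4 2-(bromomethyl)-5-(tert-butyldimethylsilyloxy)-4H-pyran-4-one
Product: 5 bis{[5-(tert-butyldimethylsilyloxy)-4-oxo-4H-pyran-2-yl]methyl} ether
Conditions: Ag2O (1.5 equiv), 4 Å MS, CH2Cl2, rt, dark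
Reagents that add atoms: none
Why: In this Ag2O-promoted Williamson-type etherification silver assists loss of bromide from the activated bromide while the alcohol attacks, without a strong base that could move or cleave the silyl ethers.

Step 5
Reactants: 5 bis{[5-(tert-butyldimethylsilyloxy)-4-oxo-4H-pyran-2-yl]methyl} ether; 6 nitromethane (two molecules per molecule of 5, one for each ring)
Product: 9 bis[4,5-bis(tert-butyldimethylsilyloxy)-2-nitrobenzyl] ether, via bis(4-silyloxypyrylium) bis(triflate) 7 (not isolated), via ring-opened bis(nitrodienone) 8 (not isolated)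
Conditions: TBSOTf (2.3 equiv), CH2Cl2, 0 °C to rt; then MeNO2 (10 equiv), i-Pr2NEt (5 equiv), −40 °C to 40 °C, dark
Reagents that add atoms: tert-butyldimethylsilyl trifluoromethanesulfonate, CC(C)(C)[Si](C)(C)OS(=O)(=O)C(F)(F)F; nitromethane, C[N+](=O)[O-]
Why: Proposed new method: two equivalents of TBSOTf silylate the two pyranone carbonyl oxygens to give the bis(4-silyloxypyrylium) salt 7, one nitronate formed from nitromethane and i-Pr2NEt adds per ring at the unsubstituted alpha carbon (pyranone C6), and each 2H-pyran opens in a thermal six-electron electrocyclic reaction to the dienone of 8, whose ketone is the old pyranone C2. Ring opening is reversible, so the geometry with the nitromethyl group turned toward the ketone is available, and from it the nitromethyl carbon, deprotonated again, adds to that ketone in an intramolecular Henry (nitro-aldol) reaction, a 6-exo-trig closure that forms each carbocycle, before E1cB loss of water aromatizes; per ring C1–C2 and C2–C3 are made and the ring oxygen leaves as water. The closest known reactions are the conversion of 2,4,6-trisubstituted pyrylium salts into nitrobenzenes with nitromethane and base and the silyl-triflate-promoted addition of carbon nucleophiles to the alpha carbon of 4-pyranones. No stereocenter is set, since the two sp3 centres of each aldol adduct are lost on dehydration. The step needs alpha and not gamma attack on the pyrylium ion: the gamma carbon carries its own silyloxy group and is flanked by the second one, and both alpha carbons lead to the same arene. The balanced equation consumes two molecules each of TBSOTf and nitromethane per molecule of 5, and the silyl group placed on each carbonyl oxygen stays as the C5 aryl silyl ether, so all four catechol oxygens leave the step protected alike.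

Step 6
Reactants: 9 bis[4,5-bis(tert-butyldimethylsilyloxy)-2-nitrobenzyl] ether
Product: 10 bis[2-amino-4,5-bis(tert-butyldimethylsilyloxy)benzyl] ether
Conditions: H2 (1 atm), 5% Pt/C, EtOAc, rt, dark
Reagents that add atoms: none
Why: Catalytic hydrogenation of aromatic nitro groups over Pt/C is fast under neutral aprotic conditions, and platinum, unlike palladium, should leave the dibenzyl ether C–O bonds and the aryl silyl ethers intact.

Step 7
Reactants: 10 bis[2-amino-4,5-bis(tert-butyldimethylsilyloxy)benzyl] ether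
Product: 11 bis[2-amino-3-bromo-4,5-bis(tert-butyldimethylsilyloxy)benzyl] ether
Conditions: NBS (2.05 equiv), MeCN, −20 °C to 0 °C, dark
Reagents that add atoms: N-bromosuccinimide, O=C1CCC(=O)N1Br
Why: In this electrophilic aromatic bromination C3 is the only open position ortho to the amine (C1 and the para position C5 are substituted) and is also ortho to the C4 silyloxy group, whereas C6 is meta to nitrogen and has one ortho donor only.

Step 8
Reactants: 11 bis[2-amino-3-bromo-4,5-bis(tert-butyldimethylsilyloxy)benzyl] ether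
Product: 13 bis[2,3-dibromo-4,5-bis(tert-butyldimethylsilyloxy)benzyl] ether, via bis(diazonium) dibromide 12 (not isolated)
Conditions: t-BuONO (3 equiv), CuBr2 (3 equiv), MeCN, 0 °C to rt, slow addition of 11
Reagents that add atoms: copper dibromide, [Cu+2].[Br-].[Br-]
Why: In this Sandmeyer bromination under aprotic diazotization tert-butyl nitrite converts each amine into the diazonium ion and CuBr2 transfers bromine to the aryl radical formed on loss of nitrogen, the high CuBr2 concentration letting bromine capture outrun hydrogen abstraction.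

Step 9
Reactants: 13 bis[2,3-dibromo-4,5-bis(tert-butyldimethylsilyloxy)benzyl] ether
Product: 14 bis(2,3-dibromo-4,5-dihydroxybenzyl) ether
Conditions: TBAF (5 equiv), AcOH (6 equiv), THF, 0 °C, Ar
Reagents that add atoms: none
Why: Fluoride desilylation cleaves the four aryl Si–O bonds, and the acetic acid buffer keeps the freed catechols protonated, which should suppress quinone methide formation at the para-hydroxybenzyl ether and air oxidation.

**Compound list**

1 | kojic acid, 5-hydroxy-2-(hydroxymethyl)-4H-pyran-4-one | OCc1cc(=O)c(O)co1 | starting material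
2 | 5-(tert-butyldimethylsilyloxy)-2-[(tert-butyldimethylsilyloxy)methyl]-4H-pyran-4-one | CC(C)(C)[Si](C)(C)OCc1cc(=O)c(O[Si](C)(C)C(C)(C)C)co1 | intermediate
3 | 5-(tert-butyldimethylsilyloxy)-2-(hydroxymethyl)-4H-pyran-4-one | OCc1cc(=O)c(O[Si](C)(C)C(C)(C)C)co1 | intermediate
4 | 2-(bromomethyl)-5-(tert-butyldimethylsilyloxy)-4H-pyran-4-one | BrCc1cc(=O)c(O[Si](C)(C)C(C)(C)C)co1 | intermediate
5 | bis{[5-(tert-butyldimethylsilyloxy)-4-oxo-4H-pyran-2-yl]methyl} ether | CC(C)(C)[Si](C)(C)Oc1coc(COCc2cc(=O)c(O[Si](C)(C)C(C)(C)C)co2)cc1=O | intermediate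
6 | nitromethane | C[N+](=O)[O-] | starting material
7 | bis{[4,5-bis(tert-butyldimethylsilyloxy)pyrylium-2-yl]methyl} ether bis(trifluoromethanesulfonate) | CC(C)(C)[Si](C)(C)Oc1c[o+]c(COCc2cc(O[Si](C)(C)C(C)(C)C)c(O[Si](C)(C)C(C)(C)C)c[o+]2)cc1O[Si](C)(C)C(C)(C)C.[O-]S(=O)(=O)C(F)(F)F.[O-]S(=O)(=O)C(F)(F)F | intermediate (not isolated)
8 | bis[(3E,5E)-4,5-bis(tert-butyldimethylsilyloxy)-7-nitro-2-oxohepta-3,5-dien-1-yl] ether (in each chain C2 and C5 are cis across C3=C4 as in the ring, and C4 and the nitromethyl carbon C7 are cis across C5=C6, the geometry that can close) | [O-][N+](=O)C/C=C(O[Si](C)(C)C(C)(C)C)\C(O[Si](C)(C)C(C)(C)C)=C/C(=O)COCC(=O)/C=C(O[Si](C)(C)C(C)(C)C)\C(O[Si](C)(C)C(C)(C)C)=C/C[N+](=O)[O-] | intermediate (not isolated)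
9 | bis[4,5-bis(tert-butyldimethylsilyloxy)-2-nitrobenzyl] ether | CC(C)(C)[Si](C)(C)Oc1cc(COCc2cc(O[Si](C)(C)C(C)(C)C)c(O[Si](C)(C)C(C)(C)C)cc2[N+](=O)[O-])c([N+](=O)[O-])cc1O[Si](C)(C)C(C)(C)C | intermediate
10 | bis[2-amino-4,5-bis(tert-butyldimethylsilyloxy)benzyl] ether | CC(C)(C)[Si](C)(C)Oc1cc(COCc2cc(O[Si](C)(C)C(C)(C)C)c(O[Si](C)(C)C(C)(C)C)cc2N)c(N)cc1O[Si](C)(C)C(C)(C)C | intermediate
11 | bis[2-amino-3-bromo-4,5-bis(tert-butyldimethylsilyloxy)benzyl] ether | CC(C)(C)[Si](C)(C)Oc1cc(COCc2cc(O[Si](C)(C)C(C)(C)C)c(O[Si](C)(C)C(C)(C)C)c(Br)c2N)c(N)c(Br)c1O[Si](C)(C)C(C)(C)C | intermediate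
12 | bis(diazonium) dibromide of 11 | CC(C)(C)[Si](C)(C)Oc1cc(COCc2cc(O[Si](C)(C)C(C)(C)C)c(O[Si](C)(C)C(C)(C)C)c(Br)c2[N+]#N)c([N+]#N)c(Br)c1O[Si](C)(C)C(C)(C)C.[Br-].[Br-] | intermediate (not isolated)
13 | bis[2,3-dibromo-4,5-bis(tert-butyldimethylsilyloxy)benzyl] ether | CC(C)(C)[Si](C)(C)Oc1cc(COCc2cc(O[Si](C)(C)C(C)(C)C)c(O[Si](C)(C)C(C)(C)C)c(Br)c2Br)c(Br)c(Br)c1O[Si](C)(C)C(C)(C)C | intermediate
14 | bis(2,3-dibromo-4,5-dihydroxybenzyl) ether | Oc1cc(COCc2cc(O)c(O)c(Br)c2Br)c(Br)c(Br)c1O | target

**Step count**

Total steps: 9. Longest linear sequence: 9 steps (1 → 2 → 3 → 4 → 5 → 9 → 10 → 11 → 13 → 14).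

**Steps most likely to fail**

Step 5 (proposed method). Several processes may divert it. The nitronate may add at the gamma carbon and expel silanolate. The amine base may deprotonate the CH2O arm of the pyrylium ion instead of delivering the nucleophile. Silyl transfer to the nitronate may return the pyranone. Ring opening may settle in the dienone geometry whose nitromethyl group points away from the ketone, so that the sequence stops at the open-chain stage in one or both rings. Released water may strip the silyl ether para to the nitro group.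

The fallback builds the same dinitro ether from a preformed arene by known reactions. No numbered compound before 9 can serve as its starting point, because all of them still hold the pyranone ring whose conversion is at risk. It therefore sets out from commercial 4,5-dihydroxy-2-nitrobenzaldehyde F1 and comes back to the route at compound 9. Silylation (TBSCl, imidazole, DMF) should give 4,5-bis(tert-butyldimethylsilyloxy)-2-nitrobenzaldehyde F2. Reduction with NaBH4 in THF/MeOH at −20 °C should give 4,5-bis(tert-butyldimethylsilyloxy)-2-nitrobenzyl alcohol F3. Half of it is converted with CBr4 and PPh3 into 4,5-bis(tert-butyldimethylsilyloxy)-2-nitrobenzyl bromide F4, and Ag2O coupling of F3 with F4 in CH2Cl2 should give 9.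

Step 8. Several processes may lower the twofold Sandmeyer reaction. Diazotization of two hindered amines in one molecule may be incomplete. A diazonium group may couple with a remaining amine. The aryl radical may be reduced, or may abstract hydrogen from the benzylic CH2 of the other ring (1,5-hydrogen transfer through the ether) before bromine transfer. The silyl group para to the diazonium group may be lost.

The fallback moves the Sandmeyer reaction to a monomer and forms the central ether last. It sets out from compound 2 and comes back at compound 13, and it presupposes that the ring construction of step 5 has been shown to work. TBSOTf in CH2Cl2 should give 4,5-bis(tert-butyldimethylsilyloxy)-2-[(tert-butyldimethylsilyloxy)methyl]pyrylium triflate F5 (not isolated). Nitromethane 6 and i-Pr2NEt should lead through (3E,5E)-1,4,5-tris(tert-butyldimethylsilyloxy)-7-nitrohepta-3,5-dien-2-one F6 (not isolated) to tert-butyl{[4,5-bis(tert-butyldimethylsilyloxy)-2-nitrobenzyl]oxy}dimethylsilane F7. Hydrogenation (H2, Pt/C, EtOAc) should give 4,5-bis(tert-butyldimethylsilyloxy)-2-[(tert-butyldimethylsilyloxy)methyl]aniline F8. NBS should give 2-bromo-3,4-bis(tert-butyldimethylsilyloxy)-6-[(tert-butyldimethylsilyloxy)methyl]aniline F9. t-BuONO and CuBr2 should convert it, through 2-bromo-3,4-bis(tert-butyldimethylsilyloxy)-6-[(tert-butyldimethylsilyloxy)methyl]benzenediazonium bromide F10 (not isolated), into tert-butyl{[2,3-dibromo-4,5-bis(tert-butyldimethylsilyloxy)benzyl]oxy}dimethylsilane F11; here no ether C–H lies within reach of the aryl radical and only one diazonium group per molecule has to react. AcOH/THF/H2O should free 2,3-dibromo-4,5-bis(tert-butyldimethylsilyloxy)benzyl alcohol F12. Half of it is converted with CBr4 and PPh3 into 2,3-dibromo-4,5-bis(tert-butyldimethylsilyloxy)benzyl bromide F13, and Ag2O coupling of F12 with F13 should give 13.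

Step 7. NBS may oxidize the electron-rich 4-silyloxyaniline rings, may brominate on nitrogen, or may attack C6 if the hindered C3 reacts slowly. The fallback tames the ring by masking the amine as a carbamate. It sets out from compound 10 and comes back at compound 11. Boc2O in THF at 50 °C should give bis[2-(tert-butoxycarbonylamino)-4,5-bis(tert-butyldimethylsilyloxy)benzyl] ether F14. NBS in MeCN at rt should then give bis[3-bromo-2-(tert-butoxycarbonylamino)-4,5-bis(tert-butyldimethylsilyloxy)benzyl] ether F15, since C3 is still ortho to the carbamate nitrogen and to the C4 silyloxy group. TMSOTf and 2,6-lutidine in CH2Cl2 at 0 °C, followed by MeOH, should remove the carbamates and give 11.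

**Further compounds**

F1 | step 5 | 4,5-dihydroxy-2-nitrobenzaldehyde | O=Cc1cc(O)c(O)cc1[N+](=O)[O-]
F2 | step 5 | 4,5-bis(tert-butyldimethylsilyloxy)-2-nitrobenzaldehyde | O=Cc1cc(O[Si](C)(C)C(C)(C)C)c(O[Si](C)(C)C(C)(C)C)cc1[N+](=O)[O-]
F3 | step 5 | 4,5-bis(tert-butyldimethylsilyloxy)-2-nitrobenzyl alcohol | OCc1cc(O[Si](C)(C)C(C)(C)C)c(O[Si](C)(C)C(C)(C)C)cc1[N+](=O)[O-]
F4 | step 5 | 4,5-bis(tert-butyldimethylsilyloxy)-2-nitrobenzyl bromide | BrCc1cc(O[Si](C)(C)C(C)(C)C)c(O[Si](C)(C)C(C)(C)C)cc1[N+](=O)[O-]
F5 | step 8 | 4,5-bis(tert-butyldimethylsilyloxy)-2-[(tert-butyldimethylsilyloxy)methyl]pyrylium triflate | CC(C)(C)[Si](C)(C)OCc1cc(O[Si](C)(C)C(C)(C)C)c(O[Si](C)(C)C(C)(C)C)c[o+]1.[O-]S(=O)(=O)C(F)(F)F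
F6 | step 8 | (3E,5E)-1,4,5-tris(tert-butyldimethylsilyloxy)-7-nitrohepta-3,5-dien-2-one | CC(C)(C)[Si](C)(C)OCC(=O)/C=C(O[Si](C)(C)C(C)(C)C)\C(O[Si](C)(C)C(C)(C)C)=C/C[N+](=O)[O-]
F7 | step 8 | tert-butyl{[4,5-bis(tert-butyldimethylsilyloxy)-2-nitrobenzyl]oxy}dimethylsilane | CC(C)(C)[Si](C)(C)OCc1cc(O[Si](C)(C)C(C)(C)C)c(O[Si](C)(C)C(C)(C)C)cc1[N+](=O)[O-]
F8 | step 8 | 4,5-bis(tert-butyldimethylsilyloxy)-2-[(tert-butyldimethylsilyloxy)methyl]aniline | CC(C)(C)[Si](C)(C)OCc1cc(O[Si](C)(C)C(C)(C)C)c(O[Si](C)(C)C(C)(C)C)cc1N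
F9 | step 8 | 2-bromo-3,4-bis(tert-butyldimethylsilyloxy)-6-[(tert-butyldimethylsilyloxy)methyl]aniline | CC(C)(C)[Si](C)(C)OCc1cc(O[Si](C)(C)C(C)(C)C)c(O[Si](C)(C)C(C)(C)C)c(Br)c1N
F10 | step 8 | 2-bromo-3,4-bis(tert-butyldimethylsilyloxy)-6-[(tert-butyldimethylsilyloxy)methyl]benzenediazonium bromide | CC(C)(C)[Si](C)(C)OCc1cc(O[Si](C)(C)C(C)(C)C)c(O[Si](C)(C)C(C)(C)C)c(Br)c1[N+]#N.[Br-]
F11 | step 8 | tert-butyl{[2,3-dibromo-4,5-bis(tert-butyldimethylsilyloxy)benzyl]oxy}dimethylsilane | CC(C)(C)[Si](C)(C)OCc1cc(O[Si](C)(C)C(C)(C)C)c(O[Si](C)(C)C(C)(C)C)c(Br)c1Br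
F12 | step 8 | 2,3-dibromo-4,5-bis(tert-butyldimethylsilyloxy)benzyl alcohol | OCc1cc(O[Si](C)(C)C(C)(C)C)c(O[Si](C)(C)C(C)(C)C)c(Br)c1Br
F13 | step 8 | 2,3-dibromo-4,5-bis(tert-butyldimethylsilyloxy)benzyl bromide | BrCc1cc(O[Si](C)(C)C(C)(C)C)c(O[Si](C)(C)C(C)(C)C)c(Br)c1Br
F14 | step 7 | bis[2-(tert-butoxycarbonylamino)-4,5-bis(tert-butyldimethylsilyloxy)benzyl] ether | CC(C)(C)OC(=O)Nc1cc(O[Si](C)(C)C(C)(C)C)c(O[Si](C)(C)C(C)(C)C)cc1COCc1cc(O[Si](C)(C)C(C)(C)C)c(O[Si](C)(C)C(C)(C)C)cc1NC(=O)OC(C)(C)C
F15 | step 7 | bis[3-bromo-2-(tert-butoxycarbonylamino)-4,5-bis(tert-butyldimethylsilyloxy)benzyl] ether | CC(C)(C)OC(=O)Nc1c(Br)c(O[Si](C)(C)C(C)(C)C)c(O[Si](C)(C)C(C)(C)C)cc1COCc1cc(O[Si](C)(C)C(C)(C)C)c(O[Si](C)(C)C(C)(C)C)c(Br)c1NC(=O)OC(C)(C)C
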